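**Retrosynth­etic overview**
1. The 20-membered dilactone is opened at both C9–O ester bonds (Mitsunobu cyclodimerisation, inversion at C9) to two molecules of the (8R,9S) seco acid; the macrocycle is the last ring formed.
2. The (2Z,4Z)-dienoic acid is cut at C4=C5 into a C5 phosphonium ylide and ring-opened 5-hydroxy-3-methylbutenolide (Z-selective Wittig; the 2Z bond comes ready-made from the butenolide).
3. Key C–C bond: oxazole C4–C5, made by adding the isocyanomethyl anion (a carbanion at an innately electrophilic, imine-type carbon) to the acyl carbon of a β-lactone; this builds the oxazole and frees the C9 hydroxyl in one step.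
4. The β-lactone comes from a terminal epoxide by CO insertion; the epoxide comes from (R)-citronellal by catalyst-controlled α-chlorination (sets C9), while C8 is bought with citronellal.
5. Ring order: oxirane → oxetan-2-one → oxazole → macrodiolide.

Assumption: methyl isocyanide, 5-hydroxy-3-methylfuran-2(5H)-one and the carbonylation catalyst are taken as purchased; locants C1–C10 refer to the seco-acid chain (C1 carboxyl, C9 carbinol), and the (5S)-imidazolidinone is taken to give the (2S)-chloride (the antipodal catalyst would give the C2 epimer).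

**Route**

Step 1
Reactants: 1 (R)-citronellal, (3R)-3,7-dimethyloct-6-enal
Product: 4 (2R)-2-[(2R)-6-methylhept-5-en-2-yl]oxirane, via chloroaldehyde 2 (not isolated), via chlorohydrin 3 (not isolated)
Conditions: (5S)-5-benzyl-2,2,3-trimethylimidazolidin-4-one·CF3CO2H (10 mol%), 2,3,4,5,6,6-hexachlorocyclohexa-2,4-dien-1-one (1.2 equiv), acetone, −30 °C; pentane, filter; NaBH4, CH2Cl2/EtOH, 0 °C; then aq KOH, rt
Reagents that add atoms: none
Why: Enamine-catalysed α-chlorination in which the enamine is chlorinated on the face away from the catalyst's benzyl group, setting C2 as S under catalyst control (the methyl centre of 1 is untouched); after borohydride reduction the alkoxide closes the oxirane by intramolecular SN2 (Williamson) with inversion at the chlorine-bearing carbon, giving the (2R)-oxirane that carries the future C9–O bond.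

Step 2
Reactants: 4 (2R)-2-[(2R)-6-methylhept-5-en-2-yl]oxirane
Product: 5 (4S)-4-[(2R)-6-methylhept-5-en-2-yl]oxetan-2-one
Conditions: [(salph)Al(THF)2][Co(CO)4] (2 mol%; salph = N,N′-bis(3,5-di-tert-butylsalicylidene)-1,2-phenylenediamine dianion), CO (60 bar), DME, 50 °C
Reagents that add atoms: carbon monoxide, [C-]#[O+]
Why: Ring-expansion carbonylation of an epoxide by a Lewis acid/tetracarbonylcobaltate ion pair: Co(CO)4− opens the aluminium-activated oxirane by SN2 at the unsubstituted CH2, CO inserts and the alkoxide closes on the acyl cobalt, so the C–O bond at the stereocentre is never broken (retention; the descriptor changes from R to S only through CIP priorities).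

Step 3
Reactants: 5 (4S)-4-[(2R)-6-methylhept-5-en-2-yl]oxetan-2-one
Product: 7 (2S,3R)-3,7-dimethyl-1-(1,3-oxazol-5-yl)oct-6-en-2-ol, via isocyano ketone 6 (not isolated)
Conditions: CH3NC (2.5 equiv), n-BuLi (2.4 equiv), THF, −78 °C; then 5, −78 → −30 °C; AcOH, → rt
Reagents that add atoms: methyl isocyanide, [C-]#[N+]C
Why: Proposed new method: a Schöllkopf oxazole synthesis run on a β-lactone, in which the isocyanide-stabilised carbanion (a reversed-polarity aminomethyl anion whose carbon becomes the imine-type C4) attacks the strained lactone carbonyl (the future C5, also an innately electrophilic carbon) with acyl–oxygen cleavage, a second equivalent deprotonates the α-isocyano ketone 6 so no over-addition occurs, and on protonation the enol oxygen closes onto the isocyanide carbon to give the 4-unsubstituted 5-alkyl oxazole while the C9 alkoxide is released with retention and needs no protecting group; the closest known reactions are the acylation of α-metalated isocyanides with esters and the opening of γ- and δ-lactones by the same reagent to 5-(ω-hydroxyalkyl)oxazoles.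

Step 4
Reactants: 7 (2S,3R)-3,7-dimethyl-1-(1,3-oxazol-5-yl)oct-6-en-2-ol
Product: 9 (4R,5S)-4-methyl-6-(1,3-oxazol-5-yl)hexane-1,5-diol, via hydroxy aldehyde 8 (not isolated)
Conditions: O3, CH2Cl2/MeOH 4:1, Sudan Red 7B end-point, −78 °C; then NaBH4, −78 → 0 °C
Reagents that add atoms: ozone, [O-][O+]=O
Why: Ozonolysis with reductive work-up: the electron-rich trisubstituted alkene reacts with ozone far faster than the electron-poor oxazole (the dye end-point stops the reaction at one equivalent), and borohydride reduces the peroxidic cleavage products and aldehyde 8 to the primary alcohol; no stereocentre is involved.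

Step 5
Reactants: 9 (4R,5S)-4-methyl-6-(1,3-oxazol-5-yl)hexane-1,5-diol
Product: 10 (2S,3R)-6-iodo-3-methyl-1-(1,3-oxazol-5-yl)hexan-2-ol
Conditions: I2 (1.1 equiv), PPh3 (1.1 equiv), imidazole (1.2 equiv), CH2Cl2, 0 °C
Reagents that add atoms: iodine, II
Why: Appel-type iodination in which the unhindered primary hydroxyl is converted into its alkoxyphosphonium ion and displaced by iodide much faster than the branched secondary hydroxyl, which stays free.

Step 6
Reactants: 10 (2S,3R)-6-iodo-3-methyl-1-(1,3-oxazol-5-yl)hexan-2-ol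
Product: 11 [(4R,5S)-5-hydroxy-4-methyl-6-(1,3-oxazol-5-yl)hexyl]triphenylphosphonium iodide
Conditions: PPh3 (1.5 equiv), MeCN, 80 °C
Reagents that add atoms: triphenylphosphine, c1ccc(cc1)P(c1ccccc1)c1ccccc1
Why: SN2 quaternisation of triphenylphosphine by the primary iodide under neutral conditions, which leaves the secondary alcohol and the weakly basic oxazole alone.

Step 7
Reactants: 11 [(4R,5S)-5-hydroxy-4-methyl-6-(1,3-oxazol-5-yl)hexyl]triphenylphosphonium iodide; 12 5-hydroxy-3-methylfuran-2(5H)-one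
Product: 15 (2Z,4Z,8R,9S)-9-hydroxy-2,8-dimethyl-10-(1,3-oxazol-5-yl)deca-2,4-dienoic acid, via oxido ylide 13 (not isolated), via formyl carboxylate 14 (not isolated)
Conditions: 11, NaN(SiMe3)2 (2.0 equiv), THF/DMPU, −78 → 0 °C; then 12 pre-treated with NaN(SiMe3)2 (1.0 equiv, THF, −78 °C), −78 °C → rt; aq NaH2PO4 to pH 5
Reagents that add atoms: none
Why: Wittig olefination in which base opens lactol 12 to the cis formyl carboxylate 14, so the 2Z geometry is carried over intact from the butenolide ring, and the lithium-free non-stabilised ylide 13 adds through the kinetically preferred cis oxaphosphetane to give the new C4=C5 bond as Z; exactly two equivalents of base on 11 form the alkoxide and the ylide without metalating the oxazole.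

Step 8
Reactants: 15 (2Z,4Z,8R,9S)-9-hydroxy-2,8-dimethyl-10-(1,3-oxazol-5-yl)deca-2,4-dienoic acid (two molecules)
Product: 17 (3Z,5Z,9R,10R,13Z,15Z,19R,20R)-3,9,13,19-tetramethyl-10,20-bis(1,3-oxazol-5-ylmethyl)-1,11-dioxacycloicosa-3,5,13,15-tetraene-2,12-dione, via linear dimer 16 (not isolated)
Conditions: PPh3 (4 equiv), diisopropyl azodicarboxylate (4 equiv), toluene/THF, 0.01 M, slow addition of 15, 0 °C → rt
Reagents that add atoms: none
Why: Mitsunobu esterification used as a head-to-tail cyclodimerisation: each secondary alcohol is activated as its alkoxyphosphonium ion and displaced by the dienoate carboxylate in an SN2 step with inversion (9S to 9R, twice), and because the acid is never activated the isomerisation-prone Z,Z-dienoate is not put at risk; the two cis double bonds preclude the 10-membered monomeric lactone, so linear dimer 16 closes to the 20-membered ring.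

**Compound list**

1 | (R)-citronellal, (3R)-3,7-dimethyloct-6-enal | CC(C)=CCC[C@@H](C)CC=O | starting material
2 | (2S,3R)-2-chloro-3,7-dimethyloct-6-enal | CC(C)=CCC[C@@H](C)[C@H](Cl)C=O | intermediate (not isolated)
3 | (2S,3R)-2-chloro-3,7-dimethyloct-6-en-1-ol | CC(C)=CCC[C@@H](C)[C@H](Cl)CO | intermediate (not isolated)
4 | (2R)-2-[(2R)-6-methylhept-5-en-2-yl]oxirane | CC(C)=CCC[C@@H](C)[C@@H]1CO1 | intermediate
5 | (4S)-4-[(2R)-6-methylhept-5-en-2-yl]oxetan-2-one | CC(C)=CCC[C@@H](C)[C@@H]1CC(=O)O1 | intermediate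
6 | (4S,5R)-4-hydroxy-1-isocyano-5,9-dimethyldec-8-en-2-one (formed as its dilithium alkoxide/enolate) | CC(C)=CCC[C@@H](C)[C@@H](O)CC(=O)C[N+]#[C-] | intermediate (not isolated)
7 | (2S,3R)-3,7-dimethyl-1-(1,3-oxazol-5-yl)oct-6-en-2-ol | CC(C)=CCC[C@@H](C)[C@H](Cc1cnco1)O | intermediate
8 | (4R,5S)-5-hydroxy-4-methyl-6-(1,3-oxazol-5-yl)hexanal | O=CCC[C@@H](C)[C@H](Cc1cnco1)O | intermediate (not isolated)
9 | (4R,5S)-4-methyl-6-(1,3-oxazol-5-yl)hexane-1,5-diol | OCCC[C@@H](C)[C@H](Cc1cnco1)O | intermediate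
10 | (2S,3R)-6-iodo-3-methyl-1-(1,3-oxazol-5-yl)hexan-2-ol | ICCC[C@@H](C)[C@H](Cc1cnco1)O | intermediate
11 | [(4R,5S)-5-hydroxy-4-methyl-6-(1,3-oxazol-5-yl)hexyl]triphenylphosphonium iodide | [I-].c1ccc(cc1)[P+](c1ccccc1)(c1ccccc1)CCC[C@@H](C)[C@H](Cc1cnco1)O | intermediate
12 | 5-hydroxy-3-methylfuran-2(5H)-one | CC1=CC(O)OC1=O | starting material
13 | sodium (2S,3R)-3-methyl-1-(1,3-oxazol-5-yl)-6-(triphenyl-λ5-phosphanylidene)hexan-2-olate (oxido ylide) | c1ccc(cc1)P(c1ccccc1)(c1ccccc1)=CCC[C@@H](C)[C@H](Cc1cnco1)[O-].[Na+] | intermediate (not isolated)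
14 | sodium (2Z)-2-methyl-4-oxobut-2-enoate | [Na+].[O-]C(=O)/C(C)=C\C=O | intermediate (not isolated)
15 | (2Z,4Z,8R,9S)-9-hydroxy-2,8-dimethyl-10-(1,3-oxazol-5-yl)deca-2,4-dienoic acid | C/C(C(=O)O)=C/C=C\CC[C@@H](C)[C@H](Cc1cnco1)O | intermediate
16 | (2Z,4Z,8R,9R)-9-{[(2Z,4Z,8R,9S)-9-hydroxy-2,8-dimethyl-10-(1,3-oxazol-5-yl)deca-2,4-dienoyl]oxy}-2,8-dimethyl-10-(1,3-oxazol-5-yl)deca-2,4-dienoic acid | OC(=O)/C(C)=C\C=C/CC[C@@H](C)[C@@H](Cc1cnco1)OC(=O)/C(C)=C\C=C/CC[C@@H](C)[C@H](Cc1cnco1)O | intermediate (not isolated)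
17 | (3Z,5Z,9R,10R,13Z,15Z,19R,20R)-3,9,13,19-tetramethyl-10,20-bis(1,3-oxazol-5-ylmethyl)-1,11-dioxacycloicosa-3,5,13,15-tetraene-2,12-dione (CNP0414419.1) | C/C1=C/C=C\CC[C@@H](C)[C@@H](Cc2cnco2)OC(=O)/C(C)=C\C=C/CC[C@@H](C)[C@@H](Cc2cnco2)OC1=O | target

**Step count and risks**

Total steps: 8. Longest linear sequence: 8 (from 1; compound 12 is bought). No protecting groups are used.

The three steps most likely to fail, each with a fallback:

The first is step 3, the isocyanide acylation of a β-lactone. The risks are α-deprotonation of 5 followed by β-elimination, or attack at the alkyl–oxygen carbon. The fallback sets out from epoxide 4 and by-passes 5, using a preformed heterocycle as the nucleophile. 2-(Triisopropylsilyl)-1,3-oxazole is lithiated at C5 (n-BuLi, THF, −78 °C) and the 5-lithio species opens 4 at its CH2 terminus in the presence of BF3·OEt2 to give (2S,3R)-3,7-dimethyl-1-[2-(triisopropylsilyl)-1,3-oxazol-5-yl]oct-6-en-2-ol F1. Bu4NF in THF then removes the silyl group and the route is rejoined at 7.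

The second is step 7, the Wittig reaction. The risks are loss of Z-selectivity with the oxido ylide, metalation of the oxazole, and a sluggish ring-opened butenolide partner. The fallback sets out from hydroxy aldehyde 8, isolated as its lactol when the ozonolysis of step 4 is quenched with Me2S instead of NaBH4, and builds the diene by cross-coupling and cis-semireduction. Homologation with dimethyl (1-diazo-2-oxopropyl)phosphonate (K2CO3, MeOH) gives (2S,3R)-3-methyl-1-(1,3-oxazol-5-yl)hept-6-yn-2-ol F2. Sonogashira coupling (PdCl2(PPh3)2, CuI, Et3N, MeCN) with methyl (2Z)-2-methyl-3-{[(4-methylphenyl)sulfonyl]oxy}prop-2-enoate F3 proceeds with retention of the enol tosylate geometry; F3 is made in one operation from methyl 2-methyl-3-oxopropanoate with TsCl, N-methylimidazole and LiOH. The coupling gives methyl (2Z,8R,9S)-9-hydroxy-2,8-dimethyl-10-(1,3-oxazol-5-yl)dec-2-en-4-ynoate F4. Reduction of the triple bond with Zn dust activated by Cu(OAc)2 and AgNO3 in MeOH/H2O gives methyl (2Z,4Z,8R,9S)-9-hydroxy-2,8-dimethyl-10-(1,3-oxazol-5-yl)deca-2,4-dienoate F5. Me3SnOH (1,2-dichloroethane, 70 °C) cleaves the methyl ester and the route is rejoined at 15.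

The third is step 8, the one-pot Mitsunobu cyclodimerisation. The risks are oligomers and elimination at the hindered carbinol. The fallback sets out from 15 and assembles the dimer stepwise:
- Allyl bromide and KHCO3 in DMF give prop-2-en-1-yl (2Z,4Z,8R,9S)-9-hydroxy-2,8-dimethyl-10-(1,3-oxazol-5-yl)deca-2,4-dienoate F6.
- A second portion of 15 with tert-butyldimethylsilyl triflate and 2,6-lutidine gives tert-butyldimethylsilyl (2Z,4Z,8R,9S)-9-[(tert-butyldimethylsilyl)oxy]-2,8-dimethyl-10-(1,3-oxazol-5-yl)deca-2,4-dienoate F7.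
- K2CO3 in MeOH/H2O cleaves the silyl ester of F7 to (2Z,4Z,8R,9S)-9-[(tert-butyldimethylsilyl)oxy]-2,8-dimethyl-10-(1,3-oxazol-5-yl)deca-2,4-dienoic acid F8.
- Intermolecular Mitsunobu coupling of alcohol F6 with acid F8 (PPh3, diisopropyl azodicarboxylate, toluene, 0 °C) inverts C9 of F6 and gives prop-2-en-1-yl (2Z,4Z,8R,9R)-9-{[(2Z,4Z,8R,9S)-9-[(tert-butyldimethylsilyl)oxy]-2,8-dimethyl-10-(1,3-oxazol-5-yl)deca-2,4-dienoyl]oxy}-2,8-dimethyl-10-(1,3-oxazol-5-yl)deca-2,4-dienoate F9.
- Pd(PPh3)4 and morpholine remove the allyl group to give (2Z,4Z,8R,9R)-9-{[(2Z,4Z,8R,9S)-9-[(tert-butyldimethylsilyl)oxy]-2,8-dimethyl-10-(1,3-oxazol-5-yl)deca-2,4-dienoyl]oxy}-2,8-dimethyl-10-(1,3-oxazol-5-yl)deca-2,4-dienoic acid F10.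
- HF·pyridine removes the silyl ether, and the route is rejoined at 16, now isolated.
- 16 is closed to 17 by intramolecular Mitsunobu lactonisation at 0.001 M.

**Further compounds**

F1 | step 3 | (2S,3R)-3,7-dimethyl-1-[2-(triisopropylsilyl)-1,3-oxazol-5-yl]oct-6-en-2-ol | CC(C)=CCC[C@@H](C)[C@H](Cc1cnc(o1)[Si](C(C)C)(C(C)C)C(C)C)O
F2 | step 7 | (2S,3R)-3-methyl-1-(1,3-oxazol-5-yl)hept-6-yn-2-ol | C#CCC[C@@H](C)[C@H](Cc1cnco1)O
F3 | step 7 | methyl (2Z)-2-methyl-3-{[(4-methylphenyl)sulfonyl]oxy}prop-2-enoate | COC(=O)/C(C)=C\OS(=O)(=O)c1ccc(C)cc1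
F4 | step 7 | methyl (2Z,8R,9S)-9-hydroxy-2,8-dimethyl-10-(1,3-oxazol-5-yl)dec-2-en-4-ynoate | COC(=O)/C(C)=C\C#CCC[C@@H](C)[C@H](Cc1cnco1)O
F5 | step 7 | methyl (2Z,4Z,8R,9S)-9-hydroxy-2,8-dimethyl-10-(1,3-oxazol-5-yl)deca-2,4-dienoate | COC(=O)/C(C)=C\C=C/CC[C@@H](C)[C@H](Cc1cnco1)O
F6 | step 8 | prop-2-en-1-yl (2Z,4Z,8R,9S)-9-hydroxy-2,8-dimethyl-10-(1,3-oxazol-5-yl)deca-2,4-dienoate | C=CCOC(=O)/C(C)=C\C=C/CC[C@@H](C)[C@H](Cc1cnco1)O
F7 | step 8 | tert-butyldimethylsilyl (2Z,4Z,8R,9S)-9-[(tert-butyldimethylsilyl)oxy]-2,8-dimethyl-10-(1,3-oxazol-5-yl)deca-2,4-dienoate | CC(C)(C)[Si](C)(C)OC(=O)/C(C)=C\C=C/CC[C@@H](C)[C@H](Cc1cnco1)O[Si](C)(C)C(C)(C)C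
F8 | step 8 | (2Z,4Z,8R,9S)-9-[(tert-butyldimethylsilyl)oxy]-2,8-dimethyl-10-(1,3-oxazol-5-yl)deca-2,4-dienoic acid | OC(=O)/C(C)=C\C=C/CC[C@@H](C)[C@H](Cc1cnco1)O[Si](C)(C)C(C)(C)C
F9 | step 8 | prop-2-en-1-yl (2Z,4Z,8R,9R)-9-{[(2Z,4Z,8R,9S)-9-[(tert-butyldimethylsilyl)oxy]-2,8-dimethyl-10-(1,3-oxazol-5-yl)deca-2,4-dienoyl]oxy}-2,8-dimethyl-10-(1,3-oxazol-5-yl)deca-2,4-dienoate | C=CCOC(=O)/C(C)=C\C=C/CC[C@@H](C)[C@@H](Cc1cnco1)OC(=O)/C(C)=C\C=C/CC[C@@H](C)[C@H](Cc1cnco1)O[Si](C)(C)C(C)(C)C
F10 | step 8 | (2Z,4Z,8R,9R)-9-{[(2Z,4Z,8R,9S)-9-[(tert-butyldimethylsilyl)oxy]-2,8-dimethyl-10-(1,3-oxazol-5-yl)deca-2,4-dienoyl]oxy}-2,8-dimethyl-10-(1,3-oxazol-5-yl)deca-2,4-dienoic acid | OC(=O)/C(C)=C\C=C/CC[C@@H](C)[C@@H](Cc1cnco1)OC(=O)/C(C)=C\C=C/CC[C@@H](C)[C@H](Cc1cnco1)O[Si](C)(C)C(C)(C)C
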